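Every C–C bond and all six stereocentres are made on arenes that carry a single oxygen, and the three remaining phenol oxygens are added at the end. The disconnection is the three C–O bonds at the carbon para to the central substituted carbon of rings B1 (indane), B2 (eight-membered ring) and B3 (dihydrobenzofuran); in each ring this is the only C–H with a C–H on both sides. One iridium-catalysed borylation with oxidative work-up turns these three C–H bonds into C–OH without touching the skeleton. Its substrate, pentamethyl ether 27, comes from an enantioselective carbene C–H insertion, a ring-closing metathesis, a rhodium-catalysed conjugate arylation and an indanone annulation.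

Key step: step 17

Labels: Cf and Cd are C2 and C3 of the dihydrobenzofuran (benzo ring B3). The eight-membered ring is B3–Ce–Cb–Cc–B2–Cd, where B2 is the methoxy-bearing ring on Cd. Ca joins Ce to ring B1 in the indane. "Anisyl" means 4-methoxyphenyl; the three anisyl groups sit on Ca, Cc and Cf and are named by the carbon that carries them.

Assumption: the (R,R)-diene (step 10) is taken to give the configuration drawn; if a test run shows the opposite sense, the mirror-image catalyst is used and nothing else changes. For Rh2(PTAD)4 (step 4), a test run settles the choice of enantiomer.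

Remark on the structures: target 30, key-step substrate 27 and key-step product 29 share one skeleton and the same configuration at all six stereocentres (Ca, Cb, Cc, Cd, Ce, Cf).

Step 1
Reactants: 1 2-bromo-6-fluorobenzonitrile; 2 (4-methoxyphenyl)methanol
Product: 3 2-bromo-6-[(4-methoxyphenyl)methoxy]benzonitrile
Conditions: NaH, THF, 0 °C → rt
Reagents that add atoms: none
Why: Nucleophilic aromatic substitution: the alkoxide of 2 displaces the fluoride activated by the ortho nitrile, and fluoride leaves far faster than bromide.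

Step 2
Reactants: 4 2-bromo-6-methoxybenzaldehyde
Product: 5 2-(2-bromo-6-methoxyphenyl)-1,3-dioxolane
Conditions: HOCH2CH2OH, p-TsOH (cat.), toluene, reflux, Dean–Stark trap
Reagents that add atoms: ethane-1,2-diol, OCCO
Why: Acid-catalysed acetalisation with removal of water masks the aldehyde for the organometallic and carbene steps.

Step 3
Reactants: 5 2-(2-bromo-6-methoxyphenyl)-1,3-dioxolane; 3 2-bromo-6-[(4-methoxyphenyl)methoxy]benzonitrile
Product: 8 hydrazone of {2-bromo-6-[(4-methoxyphenyl)methoxy]phenyl}[2-(1,3-dioxolan-2-yl)-3-methoxyphenyl]methanone (E/Z mixture), via Grignard reagent 6 (not isolated), via ketimine 7 (not isolated)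
Conditions: Mg, THF, 45 °C; 3, CuBr (5 mol %), THF, 60 °C; MeOH, 0 °C; N2H4·H2O, EtOH, 80 °C (no acid)
Reagents that add atoms: hydrazine (as hydrate), NN
Why: A Grignard reagent adds once to a nitrile to give an N-magnesio ketimine, and the free N–H ketimine then undergoes transimination with hydrazine under neutral conditions that leave the acetal intact, which avoids condensing hydrazine with a tri-ortho-substituted benzophenone.

Step 4
Reactants: 8 hydrazone
Product: 10 (2S,3R)-4-bromo-3-[2-(1,3-dioxolan-2-yl)-3-methoxyphenyl]-2-(4-methoxyphenyl)-2,3-dihydro-1-benzofuran (cis), via diazo compound 9 (not isolated)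
Conditions: MnO2, CH2Cl2, 0 °C, filter; Rh2(PTAD)4 (dirhodium tetrakis[(1-adamantyl)(phthalimido)acetate], 1 mol %, enantiomer as required for the 2S,3R product), CH2Cl2, 0 °C → rt
Reagents that add atoms: none
Why: MnO2 dehydrogenates the hydrazone to the diaryldiazomethane, and the chiral dirhodium carboxylate turns it into a donor/donor carbene that inserts into the benzylic ether C–H bond (1,5-insertion); the catalyst sets Cd (3R) and the concerted insertion gives the cis isomer at Cf.

Step 5
Reactants: 10 cis-dihydrobenzofuran acetal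
Product: 12 2-[(2R,3R)-4-bromo-2-(4-methoxyphenyl)-2,3-dihydro-1-benzofuran-3-yl]-6-methoxybenzaldehyde (trans), via trans acetal 11 (not isolated)
Conditions: TFA, CH2Cl2, 0 °C; then H2O, rt
Reagents that add atoms: water, O
Why: Acid opens the C2–O bond reversibly to the 4-methoxybenzylic cation, so Cf equilibrates to the more stable trans isomer while Cd is not involved, and water then hydrolyses the dioxolane.

Step 6
Reactants: 12 trans aldehyde
Product: 13 (2R,3R)-4-bromo-3-(2-ethenyl-3-methoxyphenyl)-2-(4-methoxyphenyl)-2,3-dihydro-1-benzofuran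
Conditions: Ph3PCH3Br, KOtBu, THF, 0 °C → rt
Reagents that add atoms: methyltriphenylphosphonium bromide, C[P+](c1ccccc1)(c1ccccc1)c1ccccc1.[Br-]
Why: Wittig methylenation of an aryl aldehyde; the ylide is not basic enough to open the dihydrobenzofuran.

Step 7
Reactants: 13 bromo styrene
Product: 15 1-[(2R,3R)-3-(2-ethenyl-3-methoxyphenyl)-2-(4-methoxyphenyl)-2,3-dihydro-1-benzofuran-4-yl]prop-2-en-1-ol (both carbinol epimers), via aryllithium 14 (not isolated)
Conditions: n-BuLi, THF, −78 °C; acrolein, −78 °C
Reagents that add atoms: prop-2-enal (acrolein), C=CC=O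
Why: Bromine–lithium exchange at −78 °C outruns addition of n-BuLi to the hindered styrene, and the aryllithium, trapped at once, adds 1,2 to acrolein; the new carbinol centre is removed in step 9.

Step 8
Reactants: 15 diene
Product: 16 cyclic allylic alcohol in which B3–Ce(H)(OH)–Cb(H)=Cc(H)–B2 closes the eight-membered ring (Z alkene; Ce epimers)
Conditions: second-generation Grubbs catalyst RuCl2(=CHPh)(H2IMes)(PCy3) (10 mol %), CH2Cl2 (2 mM), 40 °C
Reagents that add atoms: none
Why: Ring-closing metathesis: the ruthenium carbene forms on the unhindered allylic alcohol olefin and closes onto the styrene, the two arenes and Cd hold the olefins close, and an eight-membered ring can hold only the Z alkene.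

Step 9
Reactants: 16 cyclic allylic alcohol
Product: 17 cyclic Z-enone (Ce=O on ring B3; Cb=Cc; Cc on ring B2)
Conditions: MnO2, CH2Cl2, rt
Reagents that add atoms: none
Why: MnO2 oxidises allylic and benzylic alcohols selectively to the conjugated ketone.

Step 10
Reactants: 17 cyclic Z-enone; 18 (4-methoxyphenyl)boronic acid
Product: 19 ketone with Cb as CH2 and Cc bearing H and an anisyl group (this anisyl group and the Cd–Cf bond on opposite faces of the eight-membered ring)
Conditions: [RhCl(C2H4)2]2 (2.5 mol %), (1R,4R)-2,5-diphenylbicyclo[2.2.2]octa-2,5-diene (6 mol %), KOH (0.3 equiv), dioxane/H2O 10:1, 50 °C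
Reagents that add atoms: none
Why: Hayashi–Miyaura reaction: the aryl–rhodium species adds to the β-carbon of the cyclic Z-enone as it does to coumarins, the chiral diene selects the enone face and so sets Cc, and its sense is chosen so that the anisyl group enters trans to the Cd–Cf bond.

Step 11
Reactants: 19 ketone; 5 2-(2-bromo-6-methoxyphenyl)-1,3-dioxolane
Product: 21 keto aldehyde carrying a 2-formyl-3-methoxyphenyl group (ring B1) on Cb trans to the anisyl group on Cc, via keto acetal 20 (not isolated)
Conditions: Pd2(dba)3 (2.5 mol %), XPhos (6 mol %), K3PO4, toluene, 100 °C; then 2 M HCl, THF, rt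
Reagents that add atoms: water, O
Why: Palladium-catalysed α-arylation of the ketone enolate at its only α-carbon Cb; the α-aryl ketone equilibrates under the basic conditions so that ring B1 should sit trans to the neighbouring anisyl group on Cc, and dilute acid then frees the aldehyde.

Step 12
Reactants: 21 keto aldehyde
Product: 22 diol with the Ca(H)(OH)–Ce(OH) bond closed to an indane-1,2-diol fused at Ce–Cb (diastereomers at Ca and Ce)
Conditions: SmI2 (2.5 equiv), t-BuOH, THF, −78 °C → rt
Reagents that add atoms: none
Why: Samarium ketyl coupling of aldehyde and ketone (pinacol cyclisation) forms the Ca–Ce bond and the five-membered ring; both new carbinol centres are removed in steps 13 and 14.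

Step 13
Reactants: 22 diol
Product: 23 α-hydroxy ketone (Ca=O; Ce–OH)
Conditions: IBX, DMSO, rt
Reagents that add atoms: none
Why: IBX oxidises the secondary benzylic alcohol of a 1,2-diol to the α-hydroxy ketone without cleaving the C–C bond and leaves the tertiary alcohol.

Step 14
Reactants: 23 α-hydroxy ketone
Product: 24 7-methoxy-1-indanone fused at C2–C3 (Ce–Cb) to the eight-membered ring (Ce–H trans to Cb–H)
Conditions: SmI2 (3 equiv), THF/MeOH, −78 °C; then DBU (cat.), CH2Cl2, rt
Reagents that add atoms: none
Why: SmI2 cleaves the C–O bond α to the aryl ketone to give the samarium enolate; protonation and base equilibration at Ce, which is α to the ketone and benzylic, should give the isomer in which the two eight-membered-ring bonds at Ce and Cb are trans on the cyclopentanone.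

Step 15
Reactants: 24 fused indanone; 25 (4-methoxyphenyl)magnesium bromide
Product: 26 tertiary alcohol (Ca bears OH and an anisyl group)
Conditions: CeCl3, THF, −78 → 0 °C
Reagents that add atoms: none
Why: Dichloro(4-methoxyphenyl)cerium, formed from 25 and CeCl3, is nucleophilic but weakly basic and adds to the readily enolised 2-aryl-1-indanone; the configuration of the carbinol carbon is lost in step 16.

Step 16
Reactants: 26 tertiary alcohol
Product: 27 tris-deoxy pentamethyl ether of the target (Ca–H cis to Ce–H)
Conditions: Et3SiH (10 equiv), BF3·OEt2 (2 equiv), CH2Cl2, −78 °C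
Reagents that add atoms: none
Why: Ionic hydrogenation: BF3 ionises the tertiary doubly benzylic alcohol at −78 °C, where the cyclic benzylic aryl ether should stay closed, and Et3SiH delivers hydride to the planar cation at Ca on the face away from ring B3 on Ce, so Ca–H ends up cis to Ce–H.

Step 17
Reactants: 27 tris-deoxy pentamethyl ether of the target
Product: 29 pentamethyl ether of the target with three free hydroxyls, via tris(pinacolboronate) 28 (not isolated)
Conditions: [Ir(OMe)(cod)]2 (3 mol %), 4,4'-di-tert-butyl-2,2'-bipyridine (dtbpy, 6 mol %), B2pin2 (1.6 equiv), THF, 80 °C; then NaBO3·4H2O, THF/H2O, rt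
Reagents that add atoms: sodium perborate, [Na+].[O-]OB=O (the three new oxygens); bis(pinacolato)diboron, CC1(C)OB(OC1(C)C)B1OC(C)(C)C(C)(C)O1 (boron of 28 only)
Why: The trivalent iridium tris(boryl) complex formed from the precatalyst, dtbpy and B2pin2 cleaves an aryl C–H bond by oxidative addition and releases the aryl boronate by C–B reductive elimination; perborate then adds to boron and the aryl group shifts from boron to oxygen at the same carbon. The closest known reaction type is the sterically governed iridium-catalysed C–H borylation of 1,2,3-trisubstituted arenes at C5 followed by oxidation to the phenol. No ring is closed and no stereocentre is formed; the six existing ones are not touched because benzylic C–H bonds do not react under these conditions. The step needs site selectivity among 21 aryl C–H bonds, and the substrate secures it: on each of rings B1, B2 and B3 the C–H para to the central substituted carbon is the only one flanked by two C–H carbons, all others are ortho to a carbon substituent, a methoxy group or the ring oxygen, and a ring that has reacted once is blocked on both sides of boron. B2pin2 is kept near the amount consumed so that the slow borylation ortho to methoxy on the three anisyl rings stays minor.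

Step 18
Reactants: 29 pentamethyl ether triol
Product: 30 target
Conditions: BBr3 (excess), CH2Cl2, −78 → 0 °C; then MeOH/H2O
Reagents that add atoms: none
Why: BBr3 coordinates each methoxy oxygen and bromide attacks the methyl group (SN2); permethylated oligostilbenes with a trans-2-aryl-dihydrobenzofuran are known to tolerate these conditions, and a reversible opening of the benzylic C–O bond would reclose to the same trans isomer.

Compound list
1 | 2-bromo-6-fluorobenzonitrile | N#Cc1c(F)cccc1Br | starting material
2 | (4-methoxyphenyl)methanol | COc1ccc(CO)cc1 | starting material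
3 | 2-bromo-6-[(4-methoxyphenyl)methoxy]benzonitrile | COc1ccc(COc2cccc(Br)c2C#N)cc1 | intermediate
4 | 2-bromo-6-methoxybenzaldehyde | COc1cccc(Br)c1C=O | starting material
5 | 2-(2-bromo-6-methoxyphenyl)-1,3-dioxolane | COc1cccc(Br)c1C1OCCO1 | intermediate
6 | [2-(1,3-dioxolan-2-yl)-3-methoxyphenyl]magnesium bromide | COc1cccc([Mg]Br)c1C1OCCO1 | intermediate
7 | N–H ketimine of {2-bromo-6-[(4-methoxyphenyl)methoxy]phenyl}[2-(1,3-dioxolan-2-yl)-3-methoxyphenyl]methanone | COc1ccc(COc2cccc(Br)c2C(=N)c2cccc(OC)c2C2OCCO2)cc1 | intermediate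
8 | hydrazone of the same ketone (E/Z mixture) | COc1ccc(COc2cccc(Br)c2C(=NN)c2cccc(OC)c2C2OCCO2)cc1 | intermediate
9 | 1-bromo-2-{diazo[2-(1,3-dioxolan-2-yl)-3-methoxyphenyl]methyl}-3-[(4-methoxyphenyl)methoxy]benzene | COc1ccc(COc2cccc(Br)c2C(=[N+]=[N-])c2cccc(OC)c2C2OCCO2)cc1 | intermediate
10 | (2S,3R)-4-bromo-3-[2-(1,3-dioxolan-2-yl)-3-methoxyphenyl]-2-(4-methoxyphenyl)-2,3-dihydro-1-benzofuran (cis) | COc1cccc(c1C1OCCO1)[C@@H]1c2c(cccc2Br)O[C@@H]1c1ccc(OC)cc1 | intermediate
11 | (2R,3R)-4-bromo-3-[2-(1,3-dioxolan-2-yl)-3-methoxyphenyl]-2-(4-methoxyphenyl)-2,3-dihydro-1-benzofuran (trans) | COc1cccc(c1C1OCCO1)[C@@H]1c2c(cccc2Br)O[C@H]1c1ccc(OC)cc1 | intermediate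
12 | 2-[(2R,3R)-4-bromo-2-(4-methoxyphenyl)-2,3-dihydro-1-benzofuran-3-yl]-6-methoxybenzaldehyde | COc1cccc(c1C=O)[C@@H]1c2c(cccc2Br)O[C@H]1c1ccc(OC)cc1 | intermediate
13 | (2R,3R)-4-bromo-3-(2-ethenyl-3-methoxyphenyl)-2-(4-methoxyphenyl)-2,3-dihydro-1-benzofuran | COc1cccc(c1C=C)[C@@H]1c2c(cccc2Br)O[C@H]1c1ccc(OC)cc1 | intermediate
14 | [(2R,3R)-3-(2-ethenyl-3-methoxyphenyl)-2-(4-methoxyphenyl)-2,3-dihydro-1-benzofuran-4-yl]lithium | COc1cccc(c1C=C)[C@@H]1c2c(cccc2[Li])O[C@H]1c1ccc(OC)cc1 | intermediate
15 | 1-[(2R,3R)-3-(2-ethenyl-3-methoxyphenyl)-2-(4-methoxyphenyl)-2,3-dihydro-1-benzofuran-4-yl]prop-2-en-1-ol (carbinol epimers) | COc1cccc(c1C=C)[C@@H]1c2c(cccc2C(O)C=C)O[C@H]1c1ccc(OC)cc1 | intermediate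
16 | cyclic allylic alcohol: B3–Ce(H)(OH)–Cb(H)=Cc(H)–B2 closes the eight-membered ring (Z); trans-dihydrobenzofuran as in 12; Ce epimers | COc1cccc2c1/C=C\C(O)c1cccc3c1[C@@H]2[C@H](c1ccc(OC)cc1)O3 | intermediate
17 | cyclic Z-enone (Ce=O) | COc1cccc2c1/C=C\C(=O)c1cccc3c1[C@@H]2[C@H](c1ccc(OC)cc1)O3 | intermediate
18 | (4-methoxyphenyl)boronic acid | COc1ccc(B(O)O)cc1 | starting material
19 | ketone with Cb = CH2 and Cc bearing H and an anisyl group; this anisyl group trans to the Cd–Cf bond across the eight-membered ring | COc1cccc2c1[C@@H](c1ccc(OC)cc1)CC(=O)c1cccc3c1[C@@H]2[C@H](c1ccc(OC)cc1)O3 | intermediate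
20 | 19 with a 2-(1,3-dioxolan-2-yl)-3-methoxyphenyl group (ring B1) on Cb, trans to the anisyl group on Cc | COc1cccc2c1[C@@H](c1ccc(OC)cc1)[C@H](c1cccc(OC)c1C1OCCO1)C(=O)c1cccc3c1[C@@H]2[C@H](c1ccc(OC)cc1)O3 | intermediate
21 | keto aldehyde: 19 with a 2-formyl-3-methoxyphenyl group on Cb, trans to the anisyl group on Cc | COc1cccc2c1[C@@H](c1ccc(OC)cc1)[C@H](c1cccc(OC)c1C=O)C(=O)c1cccc3c1[C@@H]2[C@H](c1ccc(OC)cc1)O3 | intermediate
22 | diol: Ca(H)(OH)–Ce(OH) closed to an indane-1,2-diol fused at Ce–Cb (diastereomers at Ca, Ce) | COc1cccc2c1[C@@H](c1ccc(OC)cc1)[C@@H]1c4cccc(OC)c4C(O)C1(O)c1cccc3c1[C@@H]2[C@H](c1ccc(OC)cc1)O3 | intermediate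
23 | α-hydroxy ketone (Ca=O, Ce–OH; Ce epimers) | COc1cccc2c1[C@@H](c1ccc(OC)cc1)[C@@H]1c4cccc(OC)c4C(=O)C1(O)c1cccc3c1[C@@H]2[C@H](c1ccc(OC)cc1)O3 | intermediate
24 | 7-methoxy-1-indanone fused at Ce–Cb to the eight-membered ring; Ce–H trans to Cb–H | COc1cccc2c1[C@@H](c1ccc(OC)cc1)[C@@H]1c4cccc(OC)c4C(=O)[C@H]1c1cccc3c1[C@@H]2[C@H](c1ccc(OC)cc1)O3 | intermediate
25 | (4-methoxyphenyl)magnesium bromide | COc1ccc([Mg]Br)cc1 | starting material
26 | tertiary alcohol: Ca bears OH and an anisyl group (carbinol configuration not fixed) | COc1cccc2c1[C@@H](c1ccc(OC)cc1)[C@@H]1c4cccc(OC)c4C(O)(c4ccc(OC)cc4)[C@H]1c1cccc3c1[C@@H]2[C@H](c1ccc(OC)cc1)O3 | intermediate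
27 | tris-deoxy pentamethyl ether of the target (Ca–H cis to Ce–H, Ce–H trans to Cb–H, ring B1 trans to the anisyl group on Cc, trans-dihydrobenzofuran) | COc1ccc([C@@H]2c3c(OC)cccc3[C@H]3[C@H](c4ccc(OC)cc4)c4c(OC)cccc4[C@@H]4c5c(cccc5[C@H]23)O[C@H]4c2ccc(OC)cc2)cc1 | intermediate
28 | tris(pinacolboronate) of 27, boron at the carbon para to the central substituted carbon of rings B1, B2 and B3 | COc1ccc([C@@H]2c3c(OC)cc(B6OC(C)(C)C(C)(C)O6)cc3[C@H]3[C@H](c4ccc(OC)cc4)c4c(OC)cc(B6OC(C)(C)C(C)(C)O6)cc4[C@@H]4c5c(cc(B6OC(C)(C)C(C)(C)O6)cc5[C@H]23)O[C@H]4c2ccc(OC)cc2)cc1 | intermediate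
29 | pentamethyl ether of the target with three free hydroxyls at those carbons | COc1ccc([C@@H]2c3c(OC)cc(O)cc3[C@H]3[C@H](c4ccc(OC)cc4)c4c(OC)cc(O)cc4[C@@H]4c5c(cc(O)cc5[C@H]23)O[C@H]4c2ccc(OC)cc2)cc1 | intermediate
30 | target | Oc1ccc([C@@H]2c3c(O)cc(O)cc3[C@H]3[C@H](c4ccc(O)cc4)c4c(O)cc(O)cc4[C@@H]4c5c(cc(O)cc5[C@H]23)O[C@H]4c2ccc(O)cc2)cc1 | target

Total step count: 18. Longest linear sequence: 17 steps (4 → 5 → 8 → 10 → 12 → 13 → 15 → 16 → 17 → 19 → 21 → 22 → 23 → 24 → 26 → 27 → 29 → 30).

Steps most likely to fail

Step 17 (key step). What may go wrong: borylation spreads to the C–H bonds ortho to methoxy on the anisyl rings before the third ring has reacted, so that over-oxidised phenols form. The fallback sets out from 27 and returns at 29. The more size-sensitive iridium-catalysed arene C–H silylation ([Ir(OMe)(cod)]2, 2,4,7-trimethyl-1,10-phenanthroline, HSiMe(OSiMe3)2, norbornene, THF, 100 °C) should give the tris(silyl)arene F1, silylated at the same three carbons. Tamao–Fleming oxidation (H2O2, KHCO3, TBAF, THF/MeOH) should then turn the three C–Si bonds into C–OH and give 29.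

Step 8. What may go wrong: closure of the eight-membered ring is slow at the hindered styrene and intermolecular metathesis to oligomers takes over. The fallback sets out from 12, returns at 17 and replaces steps 6 to 9. Stille coupling of bromide 12 with tributyl(1-ethoxyvinyl)stannane (Pd(PPh3)4, toluene, 100 °C) should give the enol ether F2, and dilute HCl in THF the methyl ketone F3. An amine-mediated intramolecular aldol condensation between the acetyl group and the aldehyde (pyrrolidine, AcOH, MeOH, high dilution, 60 °C) should close the ring directly to enone 17.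

Step 16. What may go wrong: loss of a proton from the cation at Ca gives the indene and re-protonation scrambles Ce, or the acid opens the dihydrobenzofuran and the silane reduces it. The fallback sets out from 26 and returns at 27, and separates ionisation from reduction. HCl in dioxane/CH2Cl2 at 0 °C should give the tertiary benzylic chloride F4 under non-reducing conditions, in which an opened dihydrobenzofuran can only reclose. Hydrogen-atom transfer from (Me3Si)3SiH (AIBN, toluene, 80 °C) to the planar benzylic radical, again on the face away from ring B3, should give 27.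

Further compounds
F1 | step 17 | tris-deoxy pentamethyl ether of the target bearing a methylbis(trimethylsilyloxy)silyl group at the carbon para to the central substituted carbon of each of rings B1, B2 and B3 | COc1ccc([C@@H]2c3c(OC)cc([Si](C)(O[Si](C)(C)C)O[Si](C)(C)C)cc3[C@H]3[C@H](c4ccc(OC)cc4)c4c(OC)cc([Si](C)(O[Si](C)(C)C)O[Si](C)(C)C)cc4[C@@H]4c5c(cc([Si](C)(O[Si](C)(C)C)O[Si](C)(C)C)cc5[C@H]23)O[C@H]4c2ccc(OC)cc2)cc1
F2 | step 8 | 2-[(2R,3R)-4-(1-ethoxyethenyl)-2-(4-methoxyphenyl)-2,3-dihydro-1-benzofuran-3-yl]-6-methoxybenzaldehyde | COc1cccc(c1C=O)[C@@H]1c2c(cccc2C(=C)OCC)O[C@H]1c1ccc(OC)cc1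
F3 | step 8 | 2-[(2R,3R)-4-acetyl-2-(4-methoxyphenyl)-2,3-dihydro-1-benzofuran-3-yl]-6-methoxybenzaldehyde | COc1cccc(c1C=O)[C@@H]1c2c(cccc2C(C)=O)O[C@H]1c1ccc(OC)cc1
F4 | step 16 | tertiary chloride corresponding to 26 (Cl in place of OH on Ca) | COc1cccc2c1[C@@H](c1ccc(OC)cc1)[C@@H]1c4cccc(OC)c4C(Cl)(c4ccc(OC)cc4)[C@H]1c1cccc3c1[C@@H]2[C@H](c1ccc(OC)cc1)O3
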